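There are two numbers to find: the excess in noon and the excess in autumn. The winner follows from their gap.

| setting | zeta | alpha | theta | noon | autumn |
|---|---|---|---|---|---|
| left-handed substrate | 0.083 M | 0.083 M | 0.17 M | 0.083 M | 0.083 M |
| right-handed substrate | 0.083 M | 0.083 M | 0.17 M | 0.083 M | 0.083 M |
| partner | 0.083 M | 0.33 M | 0.166 M | 0.166 M | 0.166 M |
| remark | run made earlier | run made earlier | run made earlier |  |  |
| time |  |  |  | 15 min | 5.0 min |

| run | time / min | right-handed substrate / % | left-handed substrate / % | left-handed product / % |
|---|---|---|---|---|
| zeta | 1.33 | 49.4 | 44.3 | 3.7 |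
| zeta | 3.00 | 43.6 | 40.1 | 5.5 |
| zeta | 8.00 | 36.6 | 28.1 | 12.4 |
| zeta | 20.0 | 24.0 | 16.8 | 14.7 |
| alpha | 1.33 | 45.9 | 38.4 | 10.5 |
| alpha | 3.00 | 43.4 | 28.6 | 17.4 |
| alpha | 8.00 | 34.5 | 19.5 | 22.2 |
| alpha | 20.0 | 20.9 | 10.8 | 26.2 |
| theta | 1.33 | 46.2 | 40.4 | 6.3 |
| theta | 3.00 | 42.6 | 33.5 | 8.2 |
| theta | 8.00 | 34.6 | 25.5 | 15.2 |
| theta | 20.0 | 23.2 | 15.5 | 20.4 |

(scatter of a reading: 1 percentage point)

- partner is single-handed; left-handed substrate and right-handed substrate are mirror images of each other, charged as a racemate, each of them at the stated concentration
- the numbers in the tables scatter with a standard deviation of 1 percentage point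
- an excess is the difference of the two amounts in percent of their sum
- an excess is below zero if the other one leads
- the handed part of partner does not stay in what it makes, so the products of the two hands are mirror images too

- the winner by excess of right-handed substrate over left-handed substrate among what is left of the two; "neither" if no more than 2 percentage points parts them (noon / autumn / neither)
- excess of right-handed substrate over left-handed substrate among what is left of the two at the end, noon
- excess of right-handed substrate over left-handed substrate among what is left of the two at the end, autumn

Write r and l for the fractions of the charge left as right-handed and left-handed substrate, so the excess is (r − l)/(r + l). This is a kinetic resolution, and you can see both partner and time at work. Zeta rises from 13.1% at 8.00 min to 17.6% at 20.0 min, while alpha, with more partner, reads 27.8% at 8.00 min.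

So I fold both into one number, the dose n: partner charge times time, counted in units of zeta at its last reading.

n, noon = 1.50
n, autumn = 0.500

The readings on either side of these doses are:

zeta, 8.00 min: n = 0.400, excess 13.1%
alpha, 3.00 min: n = 0.596, excess 20.6%
zeta, 20.0 min: n = 1.00, excess 17.6%
alpha, 8.00 min: n = 1.59, excess 27.8%

Reading straight between them, I get:

autumn: 16.9%
noon: 26.2%

Was one number enough? Alpha at 3.00 min has a lower dose than zeta at 20.0 min. Its excess reads higher than zeta's by 3.0 percentage points, but a scatter of 1 point in each reading moves the excess of zeta at 20.0 min by about 3.5 points, more than that difference, so this pair shows no failure of n. My gap of 9.3 points is wider than that scatter, so I say noon.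

Theta, with twice the substrate, reads 19.9% at n = 2.00, less than alpha at 8.00 min. So n compares flasks of equal substrate charge, as noon and autumn are with zeta and alpha.

The forecast gives noon, with 23% and 16%, a little below my figures, and calls itself “an interpolation, not a fitted mechanism”.

The flask gives noon: 23.9% in noon and 14.9% in autumn, a gap of 9 points.

    achiral form → waste (k = 0.00290 s⁻¹)
    right-handed substrate ⇌ achiral form (K = 0.960, k = 7.30 × 10⁻⁴ s⁻¹)
    achiral form → decomposed reagent (k = 0.00140 s⁻¹)
    partner + right-handed substrate → right-handed product (k = 0.00140 L mol⁻¹ s⁻¹)
    2 partner → homo dimer (k = 0.0130 L mol⁻¹ s⁻¹)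
    left-handed substrate ⇌ achiral form (K = 0.960, k = 7.30 × 10⁻⁴ s⁻¹)
    partner + left-handed substrate → left-handed product (k = 0.0120 L mol⁻¹ s⁻¹)

Partner at the end stands at 36% of its charge in autumn and 15% in noon. Now use the dose on two neighbours of noon. Charged with 0.28 M of partner, the neighbour has n = 2.53, and noon left until 25 min has n = 2.50. At nearly equal dose, the richer flask gives 30.9% and the longer one 26.3%.

Readings and results are calculated for an exercise; noise was put on by code.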